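## Structural features

The target is a 3-hydroxyflavanone (dihydroflavonol): benzene ring A is fused through C4a and C8a to the dihydropyran-4-one ring C, which carries the 4-hydroxyphenyl ring B on C2. Ring A has no hydrogen left. It is a phloroglucinol with oxygens on C5 (free OH, hydrogen-bonded to the C4 carbonyl), C7 (free OH) and C8a (ring oxygen O1), prenyl groups on C6 and C8, and the C4 carbonyl on C4a. The only stereocentres are the adjacent C2 and C3, both R, with aryl and hydroxyl trans. C2 is a benzylic ether carbon activated by the para-hydroxyl of ring B and C3 lies alpha to the ketone, so both are at risk under forcing acid or base. The fragile parts are the two trisubstituted alkenes next to phenols (acid closes them to 2,2-dimethylchromans, electrophilic oxidants attack them first), the air-sensitive polyphenol, and the beta-aryloxy ketone, which base opens to the chalcone. Ring C is classical flavonoid chemistry; the real difficulty is a regiochemically clean, fully substituted ring A, together with a C2/C3 construction that the prenyl groups survive. The key step uses the local mirror symmetry of ring A about the C7···C4a axis. The C7 oxygen flanked by the C6 and C8 prenyl groups, the oxygens on C5 and C8a, and the single open position C4a map onto a cyclobutenone (C7 carbonyl, C4a, C5, C6) and a prenylated silyloxyalkyne (C8, C8a).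

## Logic of the disconnections

Flavonoid numbering is used for ring atoms.

27 to 26. The O1–C2 bond is cut, together with the four acetal C–O bonds of the protecting groups. This reveals an epoxy ketone in which C3 already has its final configuration and C2 the opposite one. The gain is that ring C and all deprotections fall into one operation. The demand is an acid mild enough to leave the prenyl groups alone while opening the oxirane at its benzylic carbon.

26 to 25. The two C–O bonds of the oxirane are cut. Both stereocentres then come from one face-selective oxygen transfer to an E enone. The gain is an achiral precursor. The demand is a nucleophilic oxidant that ignores the two electron-rich alkenes and a catalyst that can tell the faces of a twisted, hindered enone apart.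

25 to 20 and 23. The C4–C4a bond is cut. C4a is the only CH of ring A and lies between two coordinating oxygens, so it can be an aryl anion, and the whole C4–C3–C2–ring B unit can arrive as one acyl donor. The gain is a convergent union without electrophilic acylation, which would expose the prenylphenols to Lewis acid. The demand is ring metalation in preference to the allylic–benzylic CH2 groups, and 1,2- rather than 1,4-addition.

23 to 22 to 21. The C2=C3 alkene is cut as an olefination and the aryl O–CH2 bond as an alkylation. This reduces the ring B block to a purchased hydroxy aldehyde. The demand is E geometry only.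

20 to 18 (through 19). The three acetal O–C bonds are cut and two O–Si bonds restored. The exchange is needed because silyl ethers neither direct metalation nor resist migration to carbon. The demand is that the oxidisable triol 19 is not handled in air, so it is generated and capped in one flask.

18 to 13 and 5. The C6–C7, C7–C8 and C4a–C8a bonds are cut. This takes the hexasubstituted ring apart into a four-carbon and a two-carbon piece that each already carry one prenyl group and one oxygen. The gain is that no substituent is introduced on an aromatic ring. The demand is a regioselective ketene–alkyne union, which the oxygen of 5 provides, and thermal access to the vinylketene from 13.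

13 to 11 and 9 (through 12); 11 to 10. The C1–C2 and C3–C4 bonds of the four-membered ring are cut as a ketene–ynol ether [2+2]. This places the silyloxy group on C3 and the prenyl group on C4 by polarity alone. The gain is two simple acyclic pieces. The demand is that the aldoketene 12 is trapped faster than it dimerises and that 13 is not heated before step 5.

9 to 6 and 2. The O–Si bond is cut, and the parent ynolate 8 is traced to a 3-arylisoxazole that fragments on C5-lithiation. The gain is access to the two-carbon ynolate without an ester homologation on a formate. The demand is silylation on oxygen, which the bulky triflate favours.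

5 to 1 and 2 (through 3 and 4). The O–Si bond and the C2–C3 bond are cut. C2 of 5 is the carbon inserted by the homologation, and the prenyl CH2 migrates onto it. The ester must therefore carry the prenyl CH2 directly on its carbonyl carbon. An ester with one more methylene would give the homologue of 5 and a homoprenyl chain on ring A. The demand is carbenoid addition to the ester faster than deprotonation of its acidic alpha position.

## Other disconnections considered

Alternative 1: The cut removes the two aryl–CH2 bonds of the prenyl groups. It leads back to an acetophenone whose two ortho oxygens carry 1,1-dimethylallyl groups, 1-[4-(methoxymethoxy)-2,6-bis(2-methylbut-3-en-2-yloxy)phenyl]ethanone A2. Heating A2 would trigger two aromatic Claisen rearrangements. Each [3,3] shift would transfer the allyl unit with allylic inversion to the only free ortho carbon and, after enolisation, give the diprenyl ketone A1 without closing a ring.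
- In favour: ring A and the C4 carbon are bought together, so no benzannulation or C-acylation is needed. The only free ring carbons are the ones to be substituted. A1 needs only protection and an aldol condensation to reach a chalcone of the same kind as 25.
- Against: the two tertiary allyl ethers must be placed on hindered, hydrogen-bonded hydroxyls, in practice through the 1,1-dimethylpropargyl ethers and semihydrogenation over Pd/CaCO3 poisoned with Pb(OAc)2. Such ethers tend to lose isoprene on heating. Each new ortho-prenylphenol has to survive the heat of the second shift, where chroman formation and abnormal Claisen pathways become possible.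
- Comparison: on structure the two plans deliver the same symmetric ring A and are equal, and the regiochemical certainty is equal too. On mechanism both are thermal pericyclic; the alternative uses two separate shifts of labile ethers, the chosen plan one cascade from stable silyl ethers at lower temperature. On step economy and cost the alternative is the better one: A1 should be about four steps from a cheap ring A ketone, against five steps to 18 and two more to 25.

Alternative 2: The cut is the C2–C3 bond of ring C, redrawn as a C2–C4 bond. The precursor is the 2-aryl-3-hydroxy-2,3-dihydrobenzofuran-3-carbaldehyde A4, in which the future C4 is a tertiary carbinol and the future C3 a formyl group. A promoter such as Al(OC(CH3)3)3 would bind the hydroxy aldehyde and induce an alpha-ketol rearrangement. C2 would migrate with retention from the carbinol carbon to the formyl carbon, the carbinol would become the C4 ketone, and the five-membered ring would expand to ring C of A3.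
- In favour: the isomerisation is redox-neutral and creates the C3 hydroxyl and C4 ketone together, with no peroxide and no acid-labile epoxide near the prenyl groups. Ring strain relief and the hydrogen-bonded aryl ketone should drive it. C2 is carried over unchanged and C3 is set relative to it by the substrate. On relative stereocontrol at C3 the alternative is at least the equal of the chosen plan.
- Against: the absolute configuration at C2 must already be present in A4, and no simple catalytic method for that is at hand. The aryl carbon C4a could migrate in place of C2. Alpha-ketol shifts are reversible, and the carbinol sits beside a hexasubstituted benzene. Above all, the diprenylphloroglucinol pattern of ring A would still have to be made, for example by way of 18.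
- Comparison: on structure the alternative solves ring C where the chosen key step solves ring A, so the two are complementary rather than rival. On mechanism a Lewis-acid-templated 1,2-shift and a thermal electrocyclic cascade are equally atom-economical. On step economy A4 needs a ring A carbonyl compound, a double benzylation, a ring closure and oxidation-state changes, which is expected to be longer than steps 6 to 11. On absolute stereocontrol the chosen plan is stronger.

Alternative 3: The cut takes O1–C2 and C3–C4 apart together as the retro-[4+2] of a chroman. Ring A appears as the salicylaldehyde A6. HC(OMe)3 and acid would convert it in the flask into the 4-methoxy ortho-quinone methide A7. A7 would act as heterodiene towards the (E)-enol acetate A8 and give the 4-methoxyflavan-3-yl acetate A5 with 2,3-trans and 3,4-trans relationships.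
- In favour: the union is convergent and forms two bonds and three adjacent stereocentres in one step. The C3 oxygen comes in at the right oxidation level. The relative configuration follows from the E geometry and the exo or endo preference. In convergence and in bonds formed per step this is better than the chosen endgame.
- Against: C4 arrives as a benzylic methyl ether, so hydrolysis and oxidation to the ketone must follow, next to a very electron-rich ring and two oxidisable prenyl groups. The cycloaddition is racemic unless a chiral acid catalyst is found for this quinone methide. The regiochemistry depends on the aryl group, not the acetoxy group, controlling the polarisation of A8. Generating A7 needs acid in the presence of prenyl groups. A6 must itself come from a diprenylphloroglucinol such as 19.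
- Comparison: on structure both routes need a ring A with one open position, so they are equal and the alternative is again complementary to the ring A key step. On mechanism an inverse-demand hetero-Diels–Alder reaction is set against an epoxide opening; relative stereocontrol is equal, absolute stereocontrol is better in the chosen plan. On step economy the ring C step is shorter, but the C4 adjustment and the preparation of A6 and A8 are expected to raise the overall count.

Key step: step 5

Remarks on the chemistry:
- The Kowalski sequence inserts one carbon between the ester carbonyl and its alpha carbon. Alkyne 5 therefore has to come from ethyl 4-methylpent-3-enoate (1). Ethyl 5-methylhex-4-enoate would give the one-carbon-longer alkyne and a homoprenyl group on ring A, so it is not used. 5-Methylhex-4-enoic acid (10) remains the right source of the ketene half.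
- Compounds 1 and 6, diethyl [2-(methoxy(methyl)amino)-2-oxoethyl]phosphonate and poly-L-leucine are assumed to be catalogue items; 1 is otherwise one esterification from 4-methylpent-3-enoic acid.
- The acyl carbon is introduced by directed metalation rather than by Friedel–Crafts acetylation, and the triol 19 is not isolated; both changes keep Lewis acid and air away from the prenylphenols.

## Route

Step 1
Reactants: 1 ethyl 4-methylpent-3-enoate; 2 triisopropylsilyl trifluoromethanesulfonate
Product: 5 5-methyl-1-(triisopropylsilyloxy)hex-4-en-1-yne, via dibromo enolate 3 (not isolated), via lithium ynolate 4 (not isolated)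
Conditions: CH2Br2, lithium 2,2,6,6-tetramethylpiperidide (2.1 equiv), THF, −78 °C; n-BuLi, −78 °C → rt; then 2 (2.2 equiv), −78 → 0 °C
Reagents that add atoms: dibromomethane, BrCBr; triisopropylsilyl trifluoromethanesulfonate (2), CC(C)[Si](C(C)C)(C(C)C)OS(=O)(=O)C(F)(F)F
Why: Kowalski ester homologation with silyl trapping: LiCHBr2 adds to the ester, loss of ethoxide and enolisation give 3, bromine–lithium exchange triggers the carbenoid 1,2-shift of the prenyl CH2 to ynolate 4, and the bulky, hard silyl triflate silylates 4 on oxygen. The inserted carbon becomes C2 of 5, which is why the ester carries the prenyl CH2 directly on its carbonyl; the excess of 2 also caps the ethoxide.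

Step 2
Reactants: 6 3-phenylisoxazole; 2 triisopropylsilyl trifluoromethanesulfonate
Product: 9 ethynyloxytriisopropylsilane, via lithiated isoxazole 7 (not isolated), via lithium ethynolate 8 (not isolated)
Conditions: n-BuLi (1.0 equiv), THF, −78 → −60 °C; then 2, −78 → 0 °C; distillation
Reagents that add atoms: triisopropylsilyl trifluoromethanesulfonate (2), CC(C)[Si](C(C)C)(C(C)C)OS(=O)(=O)C(F)(F)F
Why: n-BuLi removes H5 of the isoxazole and the 5-lithio species 7 fragments by cycloreversion to benzonitrile and the parent ynolate 8, a known way to this anion; O-silylation by the hindered triflate follows the behaviour of alkyl ynolates with bulky silyl electrophiles. One equivalent of base at low temperature keeps the benzonitrile from being attacked, and it is removed by distillation.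

Step 3
Reactants: 10 5-methylhex-4-enoic acid
Product: 11 5-methylhex-4-enoyl chloride
Conditions: (COCl)2, DMF (cat.), CH2Cl2, 0 °C → rt
Reagents that add atoms: oxalyl chloride, O=C(Cl)C(=O)Cl
Why: Acid chloride formation through the DMF-derived chloroiminium salt; the by-products are gases and the low temperature spares the trisubstituted alkene from HCl addition.

Step 4
Reactants: 11 5-methylhex-4-enoyl chloride; 9 ethynyloxytriisopropylsilane
Product: 13 rac-4-(3-methylbut-2-enyl)-3-(triisopropylsilyloxy)cyclobut-2-en-1-one, via prenylketene 12 (not isolated)
Conditions: Et3N, Et2O–hexane, slow addition of 11, 0 °C → rt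
Reagents that add atoms: none
Why: Et3N dehydrochlorinates 11 to the aldoketene 12, which is trapped as it forms in a [2+2] ketene–ynol ether cycloaddition; the nucleophilic CH terminus of 9 bonds to the ketene carbonyl carbon, so the silyloxy group ends on C3 and the prenyl-bearing ketene carbon becomes C4. Slow addition keeps 12 dilute, the temperature stays below that at which 13 ring-opens, and the new stereocentre is racemic and is erased in step 5.

Step 5
Reactants: 13 rac-4-(3-methylbut-2-enyl)-3-(triisopropylsilyloxy)cyclobut-2-en-1-one; 5 5-methyl-1-(triisopropylsilyloxy)hex-4-en-1-yne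
Product: 18 2,6-bis(3-methylbut-2-enyl)-3,5-bis(triisopropylsilyloxy)phenol, via vinylketene 14 (not isolated), via vinylcyclobutenone 15 (not isolated), via dienylketene 16 (not isolated), via cyclohexadienone 17 (not isolated)
Conditions: 5 (1.2 equiv), toluene, 80 °C, then 110 °C to completion, argon
Reagents that add atoms: none
Why: Heating opens 13 by conrotatory four-electron electrocyclic cleavage of its C1–C4 bond to vinylketene 14, the prenyl-bearing carbon turning outward. The polarised ynol ether 5 adds to the ketene in a [2+2] cycloaddition in which its nucleophilic C2 (bearing the prenyl CH2) bonds to the ketene carbonyl carbon (C7–C8) and its oxygen-bearing C1 to the ketene alpha carbon (C4a–C8a), giving 15. 15 opens in a second four-electron electrocyclic step to dienylketene 16, whose termini close ring A by thermal disrotatory six-electron electrocyclisation (C6–C7) to 17, and enolisation gives phenol 18. The closest known reaction is the Danheiser benzannulation of cyclobutenones with silyloxyalkynes, including its use with 3-silyloxycyclobutenones to give phloroglucinol bis(silyl ethers). No stereocentre is created: the C4 centre of 13 becomes sp2 and 18 is achiral. The step needs regioselectivity in the ketene–alkyne cycloaddition, which the donor oxygen of 5 secures, and chemoselectivity for the ynol ether over the trisubstituted alkenes and over ketene dimerisation, which its high nucleophilicity and slight excess secure. Because 18 is symmetric there is no positional isomer, and the two flanking prenyl groups shield the new phenol from acylation by residual ketene.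

Step 6
Reactants: 18 2,6-bis(3-methylbut-2-enyl)-3,5-bis(triisopropylsilyloxy)phenol
Product: 20 1,3,5-tris(methoxymethoxy)-2,4-bis(3-methylbut-2-enyl)benzene, via diprenylphloroglucinol 19 (not isolated)
Conditions: Bu4NF, THF, 0 °C; then i-Pr2NEt, MOMCl, 0 °C → rt, one flask, argon
Reagents that add atoms: chloromethyl methyl ether, COCCl
Why: Fluoride cleaves both aryl O–Si bonds and the phenoxides of 19, together with the third phenol and the amine base, are O-alkylated in the same flask (Williamson-type ether formation), so the air-sensitive triol is never handled. Methoxymethyl is chosen because it directs the metalation of step 9 and leaves in the acid of step 11; the hard electrophile favours O- over C-alkylation.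

Step 7
Reactants: 21 4-hydroxybenzaldehyde
Product: 22 4-(methoxymethoxy)benzaldehyde
Conditions: MOMCl, i-Pr2NEt, CH2Cl2, 0 °C → rt
Reagents that add atoms: chloromethyl methyl ether, COCCl
Why: Williamson-type O-alkylation of the phenol; the aldehyde is untouched.

Step 8
Reactants: 22 4-(methoxymethoxy)benzaldehyde
Product: 23 (E)-N-methoxy-3-[4-(methoxymethoxy)phenyl]-N-methylprop-2-enamide
Conditions: (EtO)2P(O)CH2C(O)N(OMe)Me, NaH, THF, 0 °C → rt
Reagents that add atoms: diethyl [2-(methoxy(methyl)amino)-2-oxoethyl]phosphonate, CCOP(=O)(CC(=O)N(C)OC)OCC
Why: Horner–Wadsworth–Emmons olefination with an amide-stabilised phosphonate, which gives the E alkene and installs the Weinreb amide needed in step 9.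

Step 9
Reactants: 20 1,3,5-tris(methoxymethoxy)-2,4-bis(3-methylbut-2-enyl)benzene; 23 (E)-N-methoxy-3-[4-(methoxymethoxy)phenyl]-N-methylprop-2-enamide
Product: 25 (E)-3-[4-(methoxymethoxy)phenyl]-1-[2,4,6-tris(methoxymethoxy)-3,5-bis(3-methylbut-2-enyl)phenyl]prop-2-en-1-one, via aryllithium 24 (not isolated)
Conditions: n-BuLi, THF, 0 °C; then 23, −78 → 0 °C; H2O
Reagents that add atoms: none
Why: Directed ortho-metalation followed by Weinreb ketone synthesis: the only ring hydrogen lies between two OCH2OCH3 groups, whose cooperative coordination and inductive effect guide n-BuLi there to give 24. 24 adds to the amide carbonyl of 23 to a chelated tetrahedral adduct that releases the enone only on work-up, so there is no over-addition, no acid is involved, and the whole C4–C3–C2–ring B unit arrives in one operation.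

Step 10
Reactants: 25 (E)-3-[4-(methoxymethoxy)phenyl]-1-[2,4,6-tris(methoxymethoxy)-3,5-bis(3-methylbut-2-enyl)phenyl]prop-2-en-1-one
Product: 26 [(2R,3S)-3-[4-(methoxymethoxy)phenyl]oxiran-2-yl][2,4,6-tris(methoxymethoxy)-3,5-bis(3-methylbut-2-enyl)phenyl]methanone
Conditions: poly-L-leucine, urea·H2O2, DBU, THF, rt
Reagents that add atoms: hydrogen peroxide (used as its urea adduct), OO
Why: Juliá–Colonna epoxidation (a polypeptide-mediated Weitz–Scheffer reaction): the hydroperoxide anion is a nucleophilic oxidant that attacks only the enone and ignores the two electron-rich prenyl alkenes. The helical N-terminus of poly-L-leucine binds enone and peroxide and is expected to deliver oxygen to the face that gives the (2R,3S)-oxirane, as it does with chalcones; the trans relationship follows from the E alkene, so both stereocentres are set here.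

Step 11
Reactants: 26 [(2R,3S)-3-[4-(methoxymethoxy)phenyl]oxiran-2-yl][2,4,6-tris(methoxymethoxy)-3,5-bis(3-methylbut-2-enyl)phenyl]methanone
Product: 27 (2R,3R)-3,5,7-trihydroxy-2-(4-hydroxyphenyl)-6,8-bis(3-methylbut-2-enyl)-2,3-dihydrochromen-4-one (6,8-diprenylaromadendrin)
Conditions: HCl (conc. aq., few equiv), MeOH–THF, 40–45 °C
Reagents that add atoms: none
Why: Acid-catalysed acetal cleavage frees the four hydroxyls, and the phenol ortho to the ketone opens the protonated epoxide at its benzylic carbon (6-endo epoxide opening, favoured by the para-oxygenated aryl group) to close ring C. C3 keeps the configuration set in step 10 and C2 is formed with inversion or, if the benzylic carbon ionises, under the strong preference for the diequatorial 2,3-trans ring, giving (2R,3R)-27. Temperature and acid strength are kept low so that the prenyl groups do not close onto the neighbouring phenols.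

## Compound list

1 | ethyl 4-methylpent-3-enoate | CCOC(=O)CC=C(C)C | starting material
2 | triisopropylsilyl trifluoromethanesulfonate | CC(C)[Si](C(C)C)(C(C)C)OS(=O)(=O)C(F)(F)F | starting material
3 | lithium 1,1-dibromo-5-methylhexa-1,4-dien-2-olate | [Li+].[O-]C(CC=C(C)C)=C(Br)Br | intermediate (not isolated)
4 | lithium 5-methylhex-4-en-1-yn-1-olate | [Li+].[O-]C#CCC=C(C)C | intermediate (not isolated)
5 | 5-methyl-1-(triisopropylsilyloxy)hex-4-en-1-yne | CC(C)=CCC#CO[Si](C(C)C)(C(C)C)C(C)C | intermediate
6 | 3-phenylisoxazole | c1ccc(-c2ccon2)cc1 | starting material
7 | 5-lithio-3-phenylisoxazole | [Li]c1cc(-c2ccccc2)no1 | intermediate (not isolated)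
8 | lithium ethynolate | [Li+].[O-]C#C | intermediate (not isolated)
9 | ethynyloxytriisopropylsilane | C#CO[Si](C(C)C)(C(C)C)C(C)C | intermediate
10 | 5-methylhex-4-enoic acid | CC(C)=CCCC(=O)O | starting material
11 | 5-methylhex-4-enoyl chloride | CC(C)=CCCC(=O)Cl | intermediate
12 | 5-methylhexa-1,4-dien-1-one (prenylketene) | O=C=CCC=C(C)C | intermediate (not isolated)
13 | rac-4-(3-methylbut-2-enyl)-3-(triisopropylsilyloxy)cyclobut-2-en-1-one | O=C1C=C(O[Si](C(C)C)(C(C)C)C(C)C)C1CC=C(C)C | intermediate
14 | 7-methyl-3-(triisopropylsilyloxy)octa-1,3,6-trien-1-one | O=C=CC(O[Si](C(C)C)(C(C)C)C(C)C)=CCC=C(C)C | intermediate (not isolated)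
15 | 2-(3-methylbut-2-enyl)-4-[5-methyl-1-(triisopropylsilyloxy)hexa-1,4-dienyl]-3-(triisopropylsilyloxy)cyclobut-2-en-1-one | O=C1C(CC=C(C)C)=C(O[Si](C(C)C)(C(C)C)C(C)C)C1C(O[Si](C(C)C)(C(C)C)C(C)C)=CCC=C(C)C | intermediate (not isolated)
16 | 9-methyl-2-(3-methylbut-2-enyl)-3,5-bis(triisopropylsilyloxy)deca-1,3,5,8-tetraen-1-one | O=C=C(CC=C(C)C)C(O[Si](C(C)C)(C(C)C)C(C)C)=CC(O[Si](C(C)C)(C(C)C)C(C)C)=CCC=C(C)C | intermediate (not isolated)
17 | 2,6-bis(3-methylbut-2-enyl)-3,5-bis(triisopropylsilyloxy)cyclohexa-2,4-dien-1-one | O=C1C(CC=C(C)C)=C(O[Si](C(C)C)(C(C)C)C(C)C)C=C(O[Si](C(C)C)(C(C)C)C(C)C)C1CC=C(C)C | intermediate (not isolated)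
18 | 2,6-bis(3-methylbut-2-enyl)-3,5-bis(triisopropylsilyloxy)phenol | Oc1c(CC=C(C)C)c(O[Si](C(C)C)(C(C)C)C(C)C)cc(O[Si](C(C)C)(C(C)C)C(C)C)c1CC=C(C)C | intermediate
19 | 2,4-bis(3-methylbut-2-enyl)benzene-1,3,5-triol | CC(C)=CCc1c(O)cc(O)c(CC=C(C)C)c1O | intermediate (not isolated)
20 | 1,3,5-tris(methoxymethoxy)-2,4-bis(3-methylbut-2-enyl)benzene | COCOc1cc(OCOC)c(CC=C(C)C)c(OCOC)c1CC=C(C)C | intermediate
21 | 4-hydroxybenzaldehyde | O=Cc1ccc(O)cc1 | starting material
22 | 4-(methoxymethoxy)benzaldehyde | COCOc1ccc(C=O)cc1 | intermediate
23 | (E)-N-methoxy-3-[4-(methoxymethoxy)phenyl]-N-methylprop-2-enamide | COCOc1ccc(/C=C/C(=O)N(C)OC)cc1 | intermediate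
24 | [2,4,6-tris(methoxymethoxy)-3,5-bis(3-methylbut-2-enyl)phenyl]lithium | [Li]c1c(OCOC)c(CC=C(C)C)c(OCOC)c(CC=C(C)C)c1OCOC | intermediate (not isolated)
25 | (E)-3-[4-(methoxymethoxy)phenyl]-1-[2,4,6-tris(methoxymethoxy)-3,5-bis(3-methylbut-2-enyl)phenyl]prop-2-en-1-one | COCOc1ccc(/C=C/C(=O)c2c(OCOC)c(CC=C(C)C)c(OCOC)c(CC=C(C)C)c2OCOC)cc1 | intermediate
26 | [(2R,3S)-3-[4-(methoxymethoxy)phenyl]oxiran-2-yl][2,4,6-tris(methoxymethoxy)-3,5-bis(3-methylbut-2-enyl)phenyl]methanone | O=C(c1c(OCOC)c(CC=C(C)C)c(OCOC)c(CC=C(C)C)c1OCOC)[C@@H]1O[C@H]1c1ccc(OCOC)cc1 | intermediate
27 | (2R,3R)-3,5,7-trihydroxy-2-(4-hydroxyphenyl)-6,8-bis(3-methylbut-2-enyl)-2,3-dihydrochromen-4-one | CC(C)=CCc1c(O)c(CC=C(C)C)c2c(c1O)C(=O)[C@H](O)[C@@H](c1ccc(O)cc1)O2 | target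

## Step count and risk

Total step count: 11. Longest linear sequence: 7 steps (steps 2, 4, 5, 6, 9, 10, 11; the branch through steps 3 and 4 is equally long).

Least certain steps:

Step 5 (key step). The vinylketene may be lost to dimerisation or to capture by adventitious nucleophiles, or the silyloxyalkyne may rearrange thermally to a silylketene before the [2+2]. Both partners are reactive and the cascade only starts above the temperature at which these drains also operate. Fallback: the ring A triol is made by direct double C-prenylation of purchased phloroglucinol with 1-bromo-3-methylbut-2-ene in cold aqueous KOH, with chromatographic separation from mono- and tri-alkylated material. This sets out from purchased material in place of 13 and 5 and comes back to the route at 19, which is capped with MOMCl and i-Pr2NEt as in step 6. No new compound arises.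

Step 2. Silylation of the ambident ethynolate on carbon instead of oxygen would give a silylketene, and the small ynol ether may be lost during separation from benzonitrile. The parent ynolate has an unhindered carbon terminus, unlike the alkyl ynolates on which O-silylation is precedented. Fallback: a fluoride-labile alkyl ynol ether replaces the silyl ynol ether. 2-(Trimethylsilyl)ethanol, KH and trichloroethylene give [2-(1,2-dichloroethenyloxy)ethyl]trimethylsilane F1. n-BuLi (elimination, then chlorine–lithium exchange) and a methanol quench give [2-(ethynyloxy)ethyl]trimethylsilane F2. F2 is combined with 11 and Et3N as in step 4 to give rac-4-(3-methylbut-2-enyl)-3-[2-(trimethylsilyl)ethoxy]cyclobut-2-en-1-one F3. F3 is heated with 5 as in step 5 to give 2,6-bis(3-methylbut-2-enyl)-3-(triisopropylsilyloxy)-5-[2-(trimethylsilyl)ethoxy]phenol F4. Warm Bu4NF in DMF removes both oxygen substituents. The sequence sets out from 11 and 5 and comes back to the route at 19, which is capped as in step 6.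

Step 1. Deprotonation at the doubly activated alpha position of the beta,gamma-unsaturated ester may outrun carbenoid addition, with conjugation of the alkene. Fallback: the ynolate is made by oxidation of an acetylide instead of by ester homologation. 1-Bromo-3-methylbut-2-ene and HC≡CMgBr with catalytic CuCl give 5-methylhex-4-en-1-yne F5. Deprotonation with LiN(SiMe3)2 and oxygen transfer from lithium tert-butyl peroxide give the ynolate. This sets out from purchased bromide in place of 1 and comes back to the route at 4, which is silylated with 2 to give 5.

Step 9. Lateral deprotonation at the allylic–benzylic CH2 groups may compete with ring metalation, and conjugate addition to 23 with addition at the amide carbonyl. Fallback: the acyl carbon is introduced by electrophilic substitution and the enone by aldol condensation. 19, isolated under argon after the fluoride treatment of 18, is C-acetylated with Ac2O and BF3·OEt2 at 0 °C for a short time to give 1-[2,4,6-trihydroxy-3,5-bis(3-methylbut-2-enyl)phenyl]ethanone F6. NaH and MOMCl give 1-[2,4,6-tris(methoxymethoxy)-3,5-bis(3-methylbut-2-enyl)phenyl]ethanone F7. Claisen–Schmidt condensation of F7 with 22 (KOH, EtOH) sets out from 19 and comes back to the route at 25.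

Step 10. Oxygen transfer may be slow or poorly face-selective, because the ketone aryl group of 25 is twisted and flanked by four substituents that can keep the enone out of the peptide binding site. Fallback: the stereocentres are set on the small ring B fragment before the union. 23 is reduced with i-Bu2AlH to (E)-3-[4-(methoxymethoxy)phenyl]prop-2-enal F8. Iminium-catalysed epoxidation with H2O2 and (R)-2-{bis[3,5-bis(trifluoromethyl)phenyl](trimethylsilyloxy)methyl}pyrrolidine, chosen for the (2R,3S) sense it usually gives with cinnamaldehydes, would give (2R,3S)-3-[4-(methoxymethoxy)phenyl]oxirane-2-carbaldehyde F9. Addition of 24 gives {(2S,3S)-3-[4-(methoxymethoxy)phenyl]oxiran-2-yl}[2,4,6-tris(methoxymethoxy)-3,5-bis(3-methylbut-2-enyl)phenyl]methanol F10 as both carbinol epimers. Dess–Martin periodinane with NaHCO3 oxidises F10. The sequence sets out from 23 and 24 and comes back to the route at 26.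

Step 11. Acid may close a prenyl group onto its neighbouring phenol, methanol may capture the benzylic cation, or the aryl group may undergo a 1,2-shift, because deprotection and epoxide opening share one acidic medium.

## Further compounds

F0 | step 5 | none | none
F1 | step 2 | [2-(1,2-dichloroethenyloxy)ethyl]trimethylsilane | C[Si](C)(C)CCOC(Cl)=CCl
F2 | step 2 | [2-(ethynyloxy)ethyl]trimethylsilane | C[Si](C)(C)CCOC#C
F3 | step 2 | rac-4-(3-methylbut-2-enyl)-3-[2-(trimethylsilyl)ethoxy]cyclobut-2-en-1-one | O=C1C=C(OCC[Si](C)(C)C)C1CC=C(C)C
F4 | step 2 | 2,6-bis(3-methylbut-2-enyl)-3-(triisopropylsilyloxy)-5-[2-(trimethylsilyl)ethoxy]phenol | Oc1c(CC=C(C)C)c(OCC[Si](C)(C)C)cc(O[Si](C(C)C)(C(C)C)C(C)C)c1CC=C(C)C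
F5 | step 1 | 5-methylhex-4-en-1-yne | C#CCC=C(C)C
F6 | step 9 | 1-[2,4,6-trihydroxy-3,5-bis(3-methylbut-2-enyl)phenyl]ethanone | CC(=O)c1c(O)c(CC=C(C)C)c(O)c(CC=C(C)C)c1O
F7 | step 9 | 1-[2,4,6-tris(methoxymethoxy)-3,5-bis(3-methylbut-2-enyl)phenyl]ethanone | CC(=O)c1c(OCOC)c(CC=C(C)C)c(OCOC)c(CC=C(C)C)c1OCOC
F8 | step 10 | (E)-3-[4-(methoxymethoxy)phenyl]prop-2-enal | COCOc1ccc(/C=C/C=O)cc1
F9 | step 10 | (2R,3S)-3-[4-(methoxymethoxy)phenyl]oxirane-2-carbaldehyde | O=C[C@@H]1O[C@H]1c1ccc(OCOC)cc1
F10 | step 10 | {(2S,3S)-3-[4-(methoxymethoxy)phenyl]oxiran-2-yl}[2,4,6-tris(methoxymethoxy)-3,5-bis(3-methylbut-2-enyl)phenyl]methanol, both carbinol epimers | OC(c1c(OCOC)c(CC=C(C)C)c(OCOC)c(CC=C(C)C)c1OCOC)[C@@H]1O[C@H]1c1ccc(OCOC)cc1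
A1 | alternative 1 | 1-[2,6-dihydroxy-4-(methoxymethoxy)-3,5-bis(3-methylbut-2-enyl)phenyl]ethanone | CC(=O)c1c(O)c(CC=C(C)C)c(OCOC)c(CC=C(C)C)c1O
A2 | alternative 1 | 1-[4-(methoxymethoxy)-2,6-bis(2-methylbut-3-en-2-yloxy)phenyl]ethanone | CC(=O)c1c(OC(C)(C)C=C)cc(OCOC)cc1OC(C)(C)C=C
A3 | alternative 2 | (2R,3R)-3-hydroxy-7-(methoxymethoxy)-5-{[4-(methoxymethoxy)phenyl]methoxy}-2-[4-(methoxymethoxy)phenyl]-6,8-bis(3-methylbut-2-enyl)-2,3-dihydrochromen-4-one | CC(C)=CCc1c(OCOC)c(CC=C(C)C)c2c(c1OCc1ccc(OCOC)cc1)C(=O)[C@H](O)[C@@H](c1ccc(OCOC)cc1)O2
A4 | alternative 2 | (2R)-3-hydroxy-6-(methoxymethoxy)-4-{[4-(methoxymethoxy)phenyl]methoxy}-2-[4-(methoxymethoxy)phenyl]-5,7-bis(3-methylbut-2-enyl)-2,3-dihydro-1-benzofuran-3-carbaldehyde, either carbinol epimer | CC(C)=CCc1c(OCOC)c(CC=C(C)C)c2c(c1OCc1ccc(OCOC)cc1)C(O)(C=O)[C@@H](c1ccc(OCOC)cc1)O2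
A5 | alternative 3 | (2R,3S,4R)-5,7-bis(tert-butyldimethylsilyloxy)-2-[4-(tert-butyldimethylsilyloxy)phenyl]-4-methoxy-6,8-bis(3-methylbut-2-enyl)chroman-3-yl acetate (2,3-trans-3,4-trans) | CC(C)=CCc1c(O[Si](C)(C)C(C)(C)C)c(CC=C(C)C)c2c(c1O[Si](C)(C)C(C)(C)C)[C@@H](OC)[C@H](OC(C)=O)[C@@H](c1ccc(O[Si](C)(C)C(C)(C)C)cc1)O2
A6 | alternative 3 | 4,6-bis(tert-butyldimethylsilyloxy)-2-hydroxy-3,5-bis(3-methylbut-2-enyl)benzaldehyde | O=Cc1c(O)c(CC=C(C)C)c(O[Si](C)(C)C(C)(C)C)c(CC=C(C)C)c1O[Si](C)(C)C(C)(C)C
A7 | alternative 3 | 3,5-bis(tert-butyldimethylsilyloxy)-6-(methoxymethylidene)-2,4-bis(3-methylbut-2-enyl)cyclohexa-2,4-dien-1-one | COC=C1C(=O)C(CC=C(C)C)=C(O[Si](C)(C)C(C)(C)C)C(CC=C(C)C)=C1O[Si](C)(C)C(C)(C)C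
A8 | alternative 3 | (E)-2-[4-(tert-butyldimethylsilyloxy)phenyl]ethenyl acetate | CC(=O)O/C=C/c1ccc(O[Si](C)(C)C(C)(C)C)cc1
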